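## Retrosynthetic overview

1. Ketoemblide (21) is a 14-membered carbocycle bridged by a seven-membered α,β-unsaturated lactone (lactone numbering O1, C2=O, C3, C4, C5, C6, C7; C7 is the (S) quaternary carbon). The enabling feature is that C3, the lactone α-carbon, lies between the C2 carbonyl and the ring-alkene carbon C4. With C4 raised to a ketone, C3 becomes the central carbon of a 1,3-dicarbonyl unit, a soft chelated carbon nucleophile for the C3–CH2 ring closure, and the same β-keto ester is an acylketene precursor that can acylate the hindered C7 oxygen.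
2. Disconnections: C3–CH2 (macrocyclic enolate alkylation, closes the carbocycle) and C2–O on C7 (transannular acylketene capture, closes the lactone), both in one operation from acyclic 15. Next, the CH2–C(α) bond of the (Z)-enoate, by Ru-catalysed alkene–alkyne coupling of allylic methyl ether 14 with enynoate 8, which also delivers the ring ketone masked as a methyl enol ether. Last, C5–C6 (acetoacetate dianion + epoxide 12).
3. Stereochemistry: C7 from a Sharpless kinetic-resolution epoxidation; the trisubstituted diene alkene from syn-carbocupration of an ynoate; the enoate geometry from cis addition across the alkyne.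
4. Ring order: 14-membered carbocycle first, then the lactone in the same flask. End game: C4 ketone → enol triflate → C4–H alkene, then enol ether → ketone.

Key step: step 12

Remark: 14, 15 and 16 are γ-hydroxy β-keto esters that should exist largely as five-membered cyclic hemiketals; they are listed in the open keto form, which is the reacting tautomer.
Remark: the enol ether in 15–20 is drawn Z (expected from the metallacycle); either isomer would serve because it is hydrolysed in step 15. C3 of 16 and 18 is an epimer mixture of no consequence.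

## Route

Step 1
Reactants: 1 4-bromobut-1-yne
Product: 2 methyl 5-bromopent-2-ynoate
Conditions: n-BuLi, THF, −78 °C; then ClCO2Me, −78 → 0 °C
Reagents that add atoms: methyl chloroformate, COC(=O)Cl
Why: C-acylation of a lithium acetylide with a chloroformate is standard, and the primary bromide should be inert to the acetylide at −78 °C.

Step 2
Reactants: 2 methyl 5-bromopent-2-ynoate
Product: 3 methyl (2E)-5-bromo-3-(propan-2-yl)pent-2-enoate
Conditions: i-PrMgCl, CuBr·SMe2 (1:1), THF, −78 °C; then MeOH, −78 °C
Reagents that add atoms: isopropylmagnesium chloride, CC(C)[Mg]Cl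
Why: syn-carbocupration of the ynoate followed by cold protonation with retention should place isopropyl trans and the bromoethyl arm cis to the ester (kinetic control).

Step 3
Reactants: 3 methyl (2E)-5-bromo-3-(propan-2-yl)pent-2-enoate
Product: 4 (2E)-5-bromo-3-(propan-2-yl)pent-2-en-1-ol
Conditions: i-Bu2AlH (2.2 equiv), CH2Cl2, −78 °C
Reagents that add atoms: none
Why: 1,2-reduction of an enoate to the allylic alcohol by the aluminium hydride leaves the alkene geometry and the alkyl bromide untouched.

Step 4
Reactants: 4 (2E)-5-bromo-3-(propan-2-yl)pent-2-en-1-ol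
Product: 5 (2E)-5-bromo-3-(propan-2-yl)pent-2-enal
Conditions: MnO2, CH2Cl2, rt
Reagents that add atoms: none
Why: neutral allylic oxidation should keep the geometry of the trisubstituted alkene.

Step 5
Reactants: 5 (2E)-5-bromo-3-(propan-2-yl)pent-2-enal
Product: 6 (3E)-1,1,6-tribromo-4-(propan-2-yl)hexa-1,3-diene
Conditions: CBr4, PPh3, CH2Cl2, 0 °C
Reagents that add atoms: carbon tetrabromide, BrC(Br)(Br)Br
Why: the first stage of the Corey–Fuchs homologation is a Wittig-type dibromo-olefination that tolerates enals and alkyl bromides.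

Step 6
Reactants: 6 (3E)-1,1,6-tribromo-4-(propan-2-yl)hexa-1,3-diene
Product: 8 methyl (4E)-7-bromo-5-(propan-2-yl)hept-4-en-2-ynoate, via lithium acetylide 7 (not isolated)
Conditions: n-BuLi (2 equiv), THF, −78 °C; then ClCO2Me, −78 → 0 °C
Reagents that add atoms: methyl chloroformate, COC(=O)Cl
Why: the second Corey–Fuchs stage (vinyl Br/Li exchange, Fritsch–Buttenberg–Wiechell rearrangement, deprotonation) gives the acetylide, which is acylated in the same flask, the vinylic exchange being much faster than attack on the primary bromide.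

Step 7
Reactants: 9 methacrolein
Product: 10 (±)-2-methylpenta-1,4-dien-3-ol
Conditions: CH2=CHMgBr, THF, −78 → 0 °C
Reagents that add atoms: vinylmagnesium bromide, C=C[Mg]Br
Why: Grignard reagents add 1,2 to this enal.

Step 8
Reactants: 10 (±)-2-methylpenta-1,4-dien-3-ol
Product: 11 (1R)-1-[(2S)-2-methyloxiran-2-yl]prop-2-en-1-ol
Conditions: Ti(Oi-Pr)4, D-(−)-diisopropyl tartrate, t-BuOOH (0.45 equiv), 4 Å molecular sieves, CH2Cl2, −20 °C
Reagents that add atoms: tert-butyl hydroperoxide, CC(C)(C)OO
Why: in this Sharpless asymmetric epoxidation run as a kinetic resolution, the D-tartrate catalyst should epoxidise the (R)-alcohol at its more electron-rich 1,1-disubstituted alkene, on the face that makes the quaternary epoxide carbon (S) with the erythro relation, while (S)-10 and the vinyl group react slowly.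

Step 9
Reactants: 11 (1R)-1-[(2S)-2-methyloxiran-2-yl]prop-2-en-1-ol
Product: 12 (2S)-2-[(1R)-1-methoxyprop-2-en-1-yl]-2-methyloxirane
Conditions: NaH, MeI, THF, 0 °C
Reagents that add atoms: iodomethane, CI
Why: Williamson O-methylation should be clean because a Payne rearrangement would require SN2 attack at the fully substituted epoxide carbon.

Step 10
Reactants: 12 (2S)-2-[(1R)-1-methoxyprop-2-en-1-yl]-2-methyloxirane; 13 tert-butyl 3-oxobutanoate
Product: 14 tert-butyl (6S,7R)-6-hydroxy-7-methoxy-6-methyl-3-oxonon-8-enoate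
Conditions: 13, LiN(i-Pr)2 (2.1 equiv), THF, 0 °C; then 12, 0 °C → rt
Reagents that add atoms: none
Why: γ-alkylation of the acetoacetate dianion by SN2 opening of the epoxide at its unsubstituted CH2 leaves the C–O bond of the quaternary centre, and so its (S) configuration, intact.

Step 11
Reactants: 14 tert-butyl (6S,7R)-6-hydroxy-7-methoxy-6-methyl-3-oxonon-8-enoate; 8 methyl (4E)-7-bromo-5-(propan-2-yl)hept-4-en-2-ynoate
Product: 15 tert-butyl (6S,7Z,10Z,12E)-15-bromo-6-hydroxy-7-methoxy-10-(methoxycarbonyl)-6-methyl-3-oxo-13-(propan-2-yl)pentadeca-7,10,12-trienoate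
Conditions: [CpRu(MeCN)3]PF6 (10 mol %), acetone, rt; filtration through Et3N-treated silica
Reagents that add atoms: none
Why: in this ruthenium-catalysed alkene–alkyne (Alder-ene type) coupling via a ruthenacyclopentene, the new C–C bond should form at the ester-bearing alkyne carbon with cis delivery of H and the allyl carbon (ester cis to the diene), and β-hydride elimination of the only allylic hydrogen should give the methyl enol ether that masks the ring ketone.

Step 12
Reactants: 15 tert-butyl (6S,7Z,10Z,12E)-15-bromo-6-hydroxy-7-methoxy-10-(methoxycarbonyl)-6-methyl-3-oxo-13-(propan-2-yl)pentadeca-7,10,12-trienoate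
Product: 18 methyl (1S,2Z,5Z,7E)-2-methoxy-1-methyl-12,16-dioxo-8-(propan-2-yl)-15-oxabicyclo[9.3.2]hexadeca-2,5,7-triene-5-carboxylate, via macrocyclic keto ester 16 (not isolated), via acylketene 17 (not isolated)
Conditions: Cs2CO3, NaI (cat.), MeCN, 50 °C, slow addition of 15 (final ca. 1 mM); filtration, solvent change to toluene, 110 °C
Reagents that add atoms: none
Why: Stage one is the classical high-dilution macrocyclisation of a β-keto ester: Cs2CO3 draws the open keto tautomer of 15 into its chelated cesium enolate, whose central carbon (the future lactone C3) displaces the primary bromide (iodide after halide exchange) by SN2 and closes the 14-membered carbocycle in the 14-exo-tet mode. Stage two is the known thermal route from tert-butyl β-keto esters to acylketenes (loss of tert-butanol from the still enolisable α-monosubstituted ester), and the tertiary C7 hydroxyl adds to the ketene carbonyl to close the seven-membered lactone transannularly (7-exo-dig), an acylation that ordinary esterification of this hindered alcohol would not give. The one new stereocentre, C3, forms as an epimer mixture and is flattened to sp2 in step 13, so nothing has to control it, and the (S) centre at C7 is never a reacting carbon. The step needs C- over O-alkylation and ring closure over oligomerisation, which the acyclic metal-chelated enolate, the soft unhindered primary halide and slow addition should secure. It also needs the ring ketone to stay masked, since a free ketone would condense with the active methylene, and the methyl enol ether is inert to carbonate and to 110 °C.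

Step 13
Reactants: 18 methyl (1S,2Z,5Z,7E)-2-methoxy-1-methyl-12,16-dioxo-8-(propan-2-yl)-15-oxabicyclo[9.3.2]hexadeca-2,5,7-triene-5-carboxylate
Product: 19 methyl (1S,2Z,5Z,7E,11E)-2-methoxy-1-methyl-16-oxo-8-(propan-2-yl)-12-{[(trifluoromethyl)sulfonyl]oxy}-15-oxabicyclo[9.3.2]hexadeca-2,5,7,11-tetraene-5-carboxylate
Conditions: NaH (1.05 equiv), PhNTf2, THF, 0 °C → rt
Reagents that add atoms: N-phenylbis(trifluoromethanesulfonimide), O=S(=O)(N(c1ccccc1)S(=O)(=O)C(F)(F)F)C(F)(F)F
Why: only the C3–H between the two carbonyls is acidic enough for one equivalent of NaH, and O-sulfonylation of the enolate at the ketone oxygen fixes the double bond at C3=C4 and erases the C3 stereocentre.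

Step 14
Reactants: 19 methyl (1S,2Z,5Z,7E,11E)-2-methoxy-1-methyl-16-oxo-8-(propan-2-yl)-12-{[(trifluoromethyl)sulfonyl]oxy}-15-oxabicyclo[9.3.2]hexadeca-2,5,7,11-tetraene-5-carboxylate
Product: 20 methyl (1S,2Z,5Z,7E,11Z)-2-methoxy-1-methyl-16-oxo-8-(propan-2-yl)-15-oxabicyclo[9.3.2]hexadeca-2,5,7,11-tetraene-5-carboxylate
Conditions: Pd(OAc)2 (5 mol %), PPh3, HCO2H, n-Bu3N (excess), DMF, 60 °C
Reagents that add atoms: none
Why: palladium-catalysed formate reduction of a vinyl triflate (oxidative addition to zerovalent palladium, decarboxylation of formate, C–H reductive elimination) should replace OTf by H without touching the dienoate or, in the amine-buffered medium, the enol ether.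

Step 15
Reactants: 20 methyl (1S,2Z,5Z,7E,11Z)-2-methoxy-1-methyl-16-oxo-8-(propan-2-yl)-15-oxabicyclo[9.3.2]hexadeca-2,5,7,11-tetraene-5-carboxylate
Product: 21 ketoemblide
Conditions: 0.5 M aq. HCl, THF, 0 °C → rt
Reagents that add atoms: water, O
Why: acid hydrolysis of the methyl enol ether (C-protonation at the CH, addition of water, loss of methanol) should release the ring ketone, and the adjacent (S) centre is quaternary and cannot epimerise.

## Compound list

1 | 4-bromobut-1-yne | BrCCC#C | starting material
2 | methyl 5-bromopent-2-ynoate | COC(=O)C#CCCBr | intermediate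
3 | methyl (2E)-5-bromo-3-(propan-2-yl)pent-2-enoate | COC(=O)/C=C(\CCBr)C(C)C | intermediate
4 | (2E)-5-bromo-3-(propan-2-yl)pent-2-en-1-ol | OC/C=C(\CCBr)C(C)C | intermediate
5 | (2E)-5-bromo-3-(propan-2-yl)pent-2-enal | O=C/C=C(\CCBr)C(C)C | intermediate
6 | (3E)-1,1,6-tribromo-4-(propan-2-yl)hexa-1,3-diene | BrC(Br)=C/C=C(\CCBr)C(C)C | intermediate
7 | lithium (3E)-6-bromo-4-(propan-2-yl)hex-3-en-1-yn-1-ide (not isolated) | [Li]C#C/C=C(\CCBr)C(C)C | intermediate
8 | methyl (4E)-7-bromo-5-(propan-2-yl)hept-4-en-2-ynoate | COC(=O)C#C/C=C(\CCBr)C(C)C | intermediate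
9 | methacrolein (2-methylprop-2-enal) | CC(=C)C=O | starting material
10 | (±)-2-methylpenta-1,4-dien-3-ol | C=CC(O)C(C)=C | intermediate
11 | (1R)-1-[(2S)-2-methyloxiran-2-yl]prop-2-en-1-ol | C[C@]1(CO1)[C@H](O)C=C | intermediate
12 | (2S)-2-[(1R)-1-methoxyprop-2-en-1-yl]-2-methyloxirane | C[C@]1(CO1)[C@H](OC)C=C | intermediate
13 | tert-butyl 3-oxobutanoate | CC(=O)CC(=O)OC(C)(C)C | starting material
14 | tert-butyl (6S,7R)-6-hydroxy-7-methoxy-6-methyl-3-oxonon-8-enoate | CC(C)(C)OC(=O)CC(=O)CC[C@](C)(O)[C@H](OC)C=C | intermediate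
15 | tert-butyl (6S,7Z,10Z,12E)-15-bromo-6-hydroxy-7-methoxy-10-(methoxycarbonyl)-6-methyl-3-oxo-13-(propan-2-yl)pentadeca-7,10,12-trienoate | CC(C)(C)OC(=O)CC(=O)CC[C@](C)(O)/C(OC)=C/C/C(C(=O)OC)=C/C=C(\CCBr)C(C)C | intermediate
16 | 1-tert-butyl 9-methyl (5S,6Z,9Z,11E)-5-hydroxy-6-methoxy-5-methyl-2-oxo-12-(propan-2-yl)cyclotetradeca-6,9,11-triene-1,9-dicarboxylate, C1 epimers (not isolated) | COC(=O)/C1=C\C=C(\C(C)C)CCC(C(=O)OC(C)(C)C)C(=O)CC[C@](C)(O)/C(OC)=C/C1 | intermediate
17 | acylketene: methyl (5S,6Z,9Z,11E)-5-hydroxy-6-methoxy-5-methyl-2-oxo-1-(oxomethylidene)-12-(propan-2-yl)cyclotetradeca-6,9,11-triene-9-carboxylate (not isolated) | COC(=O)/C1=C\C=C(\C(C)C)CCC(=C=O)C(=O)CC[C@](C)(O)/C(OC)=C/C1 | intermediate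
18 | methyl (1S,2Z,5Z,7E)-2-methoxy-1-methyl-12,16-dioxo-8-(propan-2-yl)-15-oxabicyclo[9.3.2]hexadeca-2,5,7-triene-5-carboxylate, C11 epimers | COC(=O)/C1=C\C=C(\C(C)C)CCC2C(=O)CC[C@](C)(OC2=O)/C(OC)=C/C1 | intermediate
19 | methyl (1S,2Z,5Z,7E,11E)-2-methoxy-1-methyl-16-oxo-8-(propan-2-yl)-12-{[(trifluoromethyl)sulfonyl]oxy}-15-oxabicyclo[9.3.2]hexadeca-2,5,7,11-tetraene-5-carboxylate | COC(=O)/C1=C\C=C(\C(C)C)CCC2=C(OS(=O)(=O)C(F)(F)F)CC[C@](C)(OC2=O)/C(OC)=C/C1 | intermediate
20 | methyl (1S,2Z,5Z,7E,11Z)-2-methoxy-1-methyl-16-oxo-8-(propan-2-yl)-15-oxabicyclo[9.3.2]hexadeca-2,5,7,11-tetraene-5-carboxylate | COC(=O)/C1=C\C=C(\C(C)C)CCC2=CCC[C@](C)(OC2=O)/C(OC)=C/C1 | intermediate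
21 | ketoemblide, methyl (1S,5Z,7E,11Z)-1-methyl-2,16-dioxo-8-(propan-2-yl)-15-oxabicyclo[9.3.2]hexadeca-5,7,11-triene-5-carboxylate | COC(=O)/C1=C\C=C(\C(C)C)CCC2=CCC[C@](C)(OC2=O)C(=O)CC1 | target

## Step count and risks

Total step count: 15 (steps 1–6 west fragment, steps 7–10 east fragment, steps 11–15 union and end game).
Longest linear sequence: 11 steps (steps 1–6, then 11–15).

Steps most likely to fail:

Step 12 (key step). In stage one the ring closure may lose to intermolecular C- or O-alkylation. In stage two the cyclic hemiketal tautomer may dehydrate to an alkylidene tetrahydrofuran, or the acylketene may be captured intermolecularly, before the hindered tertiary hydroxyl adds. The fallback separates the two ring closures and replaces the thermal ketene stage by thiophilic activation of a thioester at room temperature. It sets out from 12 and comes back at 18. The dianion of S-tert-butyl 3-oxobutanethioate (LiN(i-Pr)2, THF) should open 12 to S-tert-butyl (6S,7R)-6-hydroxy-7-methoxy-6-methyl-3-oxonon-8-enethioate F1. Coupling of F1 with 8 under the conditions of step 11 should give the thioester analogue of 15, methyl (2Z,4E)-7-bromo-2-[(2Z,4S)-9-(tert-butylsulfanyl)-4-hydroxy-3-methoxy-4-methyl-7,9-dioxonon-2-en-1-yl]-5-(propan-2-yl)hepta-2,4-dienoate F2. High-dilution Cs2CO3/NaI alkylation, now worked up and purified, should give the macrocyclic β-keto thioester (S-tert-butyl analogue of 16) F3. AgO2CCF3 with Na2HPO4 in THF at room temperature should then close the lactone to 18.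

Step 11. Slow turnover with the hindered allylic ether (next to a fully substituted carbon) may let alkyne oligomerisation and catalyst decay win, and the new bond may form at the wrong alkyne carbon. The fallback joins the fragments by the reliable alkylation first and runs the alkene–alkyne coupling as a high-dilution ring closure, where bimolecular alkyne coupling is suppressed and no excess of either partner is needed. It sets out from 14 and 8 and comes back at 16. Intermolecular C-alkylation of 14 with 8 (Cs2CO3, NaI, MeCN) should give tert-butyl (6S,7R)-6-hydroxy-7-methoxy-2-[(3E)-7-methoxy-7-oxo-3-(propan-2-yl)hept-3-en-5-yn-1-yl]-6-methyl-3-oxonon-8-enoate F4. Intramolecular Alder-ene coupling of F4 ([CpRu(MeCN)3]PF6, acetone, ca. 1 mM) should close the 14-membered carbocycle to 16, which is heated in toluene as in the second stage of step 12 to give 18.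

Step 10. SN2 attack at the neopentyl-type epoxide CH2 may be slow, so that the dianion acts as a base (epoxide to allylic alcohol) or decomposes. The fallback builds the same chain through a γ-lactone; it sets out from 12 and comes back at 14. Dimethyl malonate with NaOMe in refluxing MeOH should open 12 and lactonise to methyl (5S)-5-[(1R)-1-methoxyprop-2-en-1-yl]-5-methyl-2-oxooxolane-3-carboxylate F5. Krapcho decarboxylation (LiCl, wet DMSO, 150 °C) should give (5S)-5-[(1R)-1-methoxyprop-2-en-1-yl]-5-methyloxolan-2-one F6. Addition of LiCH2CO2t-Bu (from tert-butyl acetate and LiN(i-Pr)2, THF, −78 °C) to the lactone carbonyl of F6 should give 14.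

Further compounds
F1 | step 12 | S-tert-butyl (6S,7R)-6-hydroxy-7-methoxy-6-methyl-3-oxonon-8-enethioate | CC(C)(C)SC(=O)CC(=O)CC[C@](C)(O)[C@H](OC)C=C
F2 | step 12 | methyl (2Z,4E)-7-bromo-2-[(2Z,4S)-9-(tert-butylsulfanyl)-4-hydroxy-3-methoxy-4-methyl-7,9-dioxonon-2-en-1-yl]-5-(propan-2-yl)hepta-2,4-dienoate | CC(C)(C)SC(=O)CC(=O)CC[C@](C)(O)/C(OC)=C/C/C(C(=O)OC)=C/C=C(\CCBr)C(C)C
F3 | step 12 | macrocyclic β-keto thioester, S-tert-butyl analogue of 16 (C1 epimers) | COC(=O)/C1=C\C=C(\C(C)C)CCC(C(=O)SC(C)(C)C)C(=O)CC[C@](C)(O)/C(OC)=C/C1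
F4 | step 11 | tert-butyl (6S,7R)-6-hydroxy-7-methoxy-2-[(3E)-7-methoxy-7-oxo-3-(propan-2-yl)hept-3-en-5-yn-1-yl]-6-methyl-3-oxonon-8-enoate (C2 epimers) | COC(=O)C#C/C=C(\CCC(C(=O)OC(C)(C)C)C(=O)CC[C@](C)(O)[C@H](OC)C=C)C(C)C
F5 | step 10 | methyl (5S)-5-[(1R)-1-methoxyprop-2-en-1-yl]-5-methyl-2-oxooxolane-3-carboxylate (C3 epimers) | COC(=O)C1C[C@](C)(OC1=O)[C@H](OC)C=C
F6 | step 10 | (5S)-5-[(1R)-1-methoxyprop-2-en-1-yl]-5-methyloxolan-2-one | O=C1CC[C@](C)(O1)[C@H](OC)C=C
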